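With each half numbered as a 1-benzoxepine, everything rests on closing the left cyclohexane (C5a–C6–C7–C8–C9–C9a) last, through the C5a–C6 bond. The key step is a TMSOTf-triggered epoxonium cascade of an acyclic 1,5-diepoxide bearing a (Z)-silyl enol ether and already joined through the two-carbon bridge to the finished right bicycle: the oxepane closes first, then the enol silane closes the cyclohexanone, setting C5a and C6. It exploits the trans C9a–O/C5a–CH3 fusion and the O1–C2(CH3)2–C3(O) unit of the left oxepane, the imprint of a 1,5-diepoxide. The enol silane arises regiospecifically by conjugate addition of the right-half organocopper to a diepoxy vinyl ketone; equatorial MeMgBr addition then gives the axial C7 carbinol.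

Key step: step 8

Remark on numbering: each bicyclic half is a decahydro-1-benzoxepine with O1, C2(CH3)2, C3 (O-bearing CH), C4, C5, C5a (quaternary, CH3), C6 (CH carrying the bridge), C7 (C(CH3)–O), C8, C9 and C9a (O–CH).

Assumption: the L-fructose-derived Shi ketone (ent-Shi ketone, 1,2:4,5-di-O-isopropylidene-β-L-erythro-2,3-hexodiulo-2,6-pyranose) is taken as a purchasable catalyst, and (2E,6E)-farnesyl acetate and geranyl bromide as the pure E isomers.

Step 1
Reactants: 1 (2E,6E)-farnesyl acetate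
Product: 2 (2E,6S,7S,10S)-6,7:10,11-diepoxy-3,7,11-trimethyldodec-2-en-1-yl acetate
Conditions: ent-Shi ketone (0.6 equiv), Oxone, K2CO3, Bu4NHSO4, Na2B4O7/EDTA buffer (pH 10.5), MeCN–DMM–H2O, 0 °C
Reagents that add atoms: Oxone (potassium peroxymonosulfate), [K+].[O-]S(=O)(=O)OO
Why: Shi asymmetric epoxidation: the dioxirane of the L-fructose-derived ketone epoxidises the two electron-rich trisubstituted alkenes through the spiro transition state, setting C6, C7 and C10 as S under catalyst control, while the 2,3-alkene is deactivated by the allylic acetate.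

Step 2
Reactants: 2 (2E,6S,7S,10S)-6,7:10,11-diepoxy-3,7,11-trimethyldodec-2-en-1-yl acetate
Product: 5 (3S,5aS,6R,7S,9aS)-3-(tert-butyldimethylsilyloxy)-6-(hydroxymethyl)-2,2,5a,7-tetramethyldecahydro-1-benzoxepin-7-ol, via dioxanylium triflate 3 (not isolated), via hydroxy acetate 4 (not isolated)
Conditions: TBSOTf (1.2 equiv), 2,6-di-tert-butyl-4-methylpyridine (DTBMP), CH2Cl2, –78 °C; aq NaHCO3; then K2CO3, MeOH, rt
Reagents that add atoms: tert-butyldimethylsilyl triflate, CC(C)(C)[Si](C)(C)OS(=O)(=O)C(F)(F)F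
Why: Silyl-triflate-promoted tandem oxa-/carbacyclisation of a 1,5-diepoxide: O-silylation of the terminal epoxide lets the internal epoxide oxygen close the oxepane as an epoxonium ion, the (E)-alkene opens it with inversion at the methyl-bearing carbon through a chair (trans ring fusion, CH2O equatorial), and the tertiary cation is captured anti by the acetate carbonyl (neighbouring-group participation), so that hydrolysis and methanolysis leave the C7 hydroxyl equatorial and the C7 methyl axial, with the C3 oxygen already protected as its TBS ether.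

Step 3
Reactants: 5 (3S,5aS,6R,7S,9aS)-3-(tert-butyldimethylsilyloxy)-6-(hydroxymethyl)-2,2,5a,7-tetramethyldecahydro-1-benzoxepin-7-ol
Product: 6 (3S,5aS,6S,7S,9aS)-3-(tert-butyldimethylsilyloxy)-6-(iodomethyl)-2,2,5a,7-tetramethyldecahydro-1-benzoxepin-7-ol
Conditions: PPh3, I2, imidazole, toluene–MeCN, 60 °C
Reagents that add atoms: iodine, II
Why: Appel-type iodination (PPh3/I2/imidazole): only the primary alcohol can be displaced through its alkoxyphosphonium salt, the tertiary C7 alcohol cannot react by SN2, and no stereocentre is touched.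

Step 4
Reactants: 7 geranyl bromide [(2E)-1-bromo-3,7-dimethylocta-2,6-diene]; 8 N-methoxy-N-methylacetamide
Product: 10 (4E)-N-methoxy-N,5,9-trimethyldeca-4,8-dienamide, via lithium enolate 9 (not isolated)
Conditions: LDA, THF, –78 °C; then 7, –78 → –20 °C
Reagents that add atoms: none
Why: Enolate alkylation: the lithium enolate of the Weinreb acetamide displaces the primary allylic bromide in an SN2 reaction that leaves the E alkene untouched; no stereocentre is formed.

Step 5
Reactants: 10 (4E)-N-methoxy-N,5,9-trimethyldeca-4,8-dienamide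
Product: 11 (4S,5S,8S)-4,5:8,9-diepoxy-N-methoxy-N,5,9-trimethyldecanamide
Conditions: ent-Shi ketone (0.6 equiv), Oxone, K2CO3, Bu4NHSO4, Na2B4O7/EDTA buffer (pH 10.5), MeCN–DMM–H2O, 0 °C
Reagents that add atoms: Oxone (potassium peroxymonosulfate), [K+].[O-]S(=O)(=O)OO
Why: Shi asymmetric epoxidation under catalyst control, as in step 1, converts both trisubstituted alkenes into the (4S,5S) and (8S) epoxides; the Weinreb amide is inert to buffered Oxone.

Step 6
Reactants: 11 (4S,5S,8S)-4,5:8,9-diepoxy-N-methoxy-N,5,9-trimethyldecanamide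
Product: 12 (6S,7S,10S)-6,7:10,11-diepoxy-7,11-dimethyldodec-1-en-3-one
Conditions: vinylmagnesium bromide (1.3 equiv), THF, –78 → –20 °C; AcOH/THF quench at –78 °C, then pH 7 buffer
Reagents that add atoms: vinylmagnesium bromide, C=C[Mg]Br
Why: Weinreb ketone synthesis: the chelated tetrahedral intermediate prevents over-addition, the trisubstituted epoxides are not opened by the Grignard reagent at low temperature, and the acidic low-temperature quench keeps the liberated amine from adding to the enone; no stereocentre is formed.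

Step 7
Reactants: 6 (3S,5aS,6S,7S,9aS)-3-(tert-butyldimethylsilyloxy)-6-(iodomethyl)-2,2,5a,7-tetramethyldecahydro-1-benzoxepin-7-ol; 12 (6S,7S,10S)-6,7:10,11-diepoxy-7,11-dimethyldodec-1-en-3-one
Product: 15 (2Z,6S,7S,10S)-6,7:10,11-diepoxy-7,11-dimethyl-3-(trimethylsilyloxy)dodec-2-ene carrying at C1 the [(3S,5aS,6S,7S,9aS)-3-(tert-butyldimethylsilyloxy)-2,2,5a,7-tetramethyl-7-(trimethylsilyloxy)decahydro-1-benzoxepin-6-yl]methyl group, via dilithio species 13 (not isolated), via organocopper 14 (not isolated)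
Conditions: 6, t-BuLi (3.1 equiv), Et2O–pentane, –78 °C; CuI, TMEDA, THF, –78 °C; TMSCl (5 equiv), then 12, –78 °C; Et3N, –78 → 0 °C; pentane, filtration
Reagents that add atoms: chlorotrimethylsilane, C[Si](C)(C)Cl
Why: Lithium–iodine exchange, transmetalation to the organocopper and TMSCl-assisted conjugate addition to the vinyl ketone deliver the enolate regiospecifically on the bridge side and trap it as the (Z)-silyl enol ether (s-cis enone), the tertiary alkoxide being silylated in the same pot; the bridge C–C bond is formed without creating a stereocentre and the epoxides survive at –78 °C.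

Step 8
Reactants: 15 the (Z)-trimethylsilyl enol ether diepoxide described in step 7
Product: 17 1-[(3S,5aS,6S,9aS)-3-hydroxy-2,2,5a-trimethyl-7-oxodecahydro-1-benzoxepin-6-yl]-2-[(3S,5aS,6S,7S,9aS)-3-(tert-butyldimethylsilyloxy)-7-hydroxy-2,2,5a,7-tetramethyldecahydro-1-benzoxepin-6-yl]ethane, via bis-TMS ketone 16 (not isolated)
Conditions: TMSOTf (1.1 equiv), DTBMP, CH2Cl2, –78 °C; Et3N/MeOH quench; then K2CO3, MeOH, rt
Reagents that add atoms: none
Why: Silylation of the terminal epoxide oxygen triggers attack by the neighbouring internal epoxide oxygen at the tertiary carbon (7-endo epoxide opening, oxepane closed as a bicyclic epoxonium ion), and the carbon of the Z enol silane then opens the epoxonium ion at its methyl-bearing carbon (6-endo epoxide opening, 6-(enolendo) for the nucleophile), closing the cyclohexanone last and releasing its silyl group, so that TMSOTf acts as a silyl-transfer agent and the step is overall an isomerisation. The closest known reaction type is the silyl-triflate-promoted tandem oxa-/carbacyclisation of 1,5-diepoxides terminated by an enol silane. C3 and C9a keep the epoxide configurations set by the Shi epoxidation; C5a is set by SN2-type inversion at the epoxonium carbon, which enforces the trans ring fusion (C5a–CH3 anti to C9a–H); C6 arises from the chair transition state of the Z enol silane with the bridge equatorial and is in any case equilibrated to the equatorial epimer by the K2CO3/MeOH treatment that removes both TMS ethers. The step needs endo opening at both epoxides and C- rather than O-alkylation of the enol silane; the first is secured by the trisubstituted epoxides, whose tertiary carbons carry the positive charge, and the second by the six-membered chair open to carbon together with low temperature and a hindered base that suppress protodesilylation.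

Step 9
Reactants: 17 the keto diol described in step 8
Product: 18 1-[(3S,5aS,6S,7R,9aS)-3,7-dihydroxy-2,2,5a,7-tetramethyldecahydro-1-benzoxepin-6-yl]-2-[(3S,5aS,6S,7S,9aS)-3-(tert-butyldimethylsilyloxy)-7-hydroxy-2,2,5a,7-tetramethyldecahydro-1-benzoxepin-6-yl]ethane
Conditions: MeMgBr (6 equiv), THF–Et2O, –40 → 0 °C; aq NH4Cl
Reagents that add atoms: methylmagnesium bromide, C[Mg]Br
Why: Grignard addition to the cyclohexanone: the axial C5a methyl blocks the axial trajectory by a 1,3-diaxial interaction, so the reagent attacks equatorially and sets C7 as R with the methyl equatorial and the hydroxyl axial (cis to the C5a methyl).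

Step 10
Reactants: 18 the triol described in step 9
Product: 20 1-[(3S,5aS,6S,7R,9aS)-3,7-diacetoxy-2,2,5a,7-tetramethyldecahydro-1-benzoxepin-6-yl]-2-[(3S,5aS,6S,7S,9aS)-7-acetoxy-3-(tert-butyldimethylsilyloxy)-2,2,5a,7-tetramethyldecahydro-1-benzoxepin-6-yl]ethane, via trilithium alkoxide 19 (not isolated)
Conditions: LiHMDS (3.5 equiv), THF, –78 → 0 °C; Ac2O (6 equiv), –78 °C → rt
Reagents that add atoms: acetic anhydride, CC(=O)OC(C)=O
Why: O-Acylation of the preformed lithium alkoxides: deprotonation makes the secondary C3 and the two hindered tertiary C7 oxygens nucleophilic enough for acetic anhydride, the TBS ether is untouched, and no stereocentre is affected.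

Step 11
Reactants: 20 the triacetate TBS ether described in step 10
Product: 21 CNP0169816.1, 1-[(3S,5aS,6S,7R,9aS)-3,7-diacetoxy-2,2,5a,7-tetramethyldecahydro-1-benzoxepin-6-yl]-2-[(3S,5aS,6S,7S,9aS)-7-acetoxy-3-hydroxy-2,2,5a,7-tetramethyldecahydro-1-benzoxepin-6-yl]ethane
Conditions: HF·pyridine, pyridine–THF, 0 °C → rt
Reagents that add atoms: none
Why: Fluoride-mediated desilylation: buffered HF cleaves the Si–O bond of the hindered TBS ether while secondary and tertiary acetates are stable, liberating the C3 hydroxyl of the right half without touching a stereocentre.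

Compound list

1 | (2E,6E)-farnesyl acetate | CC(=O)OC/C=C(\C)CC/C=C(\C)CCC=C(C)C | starting material
2 | (2E,6S,7S,10S)-6,7:10,11-diepoxy-3,7,11-trimethyldodec-2-en-1-yl acetate | CC(=O)OC/C=C(\C)CC[C@@H]1O[C@@]1(C)CC[C@@H]1OC1(C)C | intermediate
3 | trans-fused 2-methyl-1,3-dioxan-2-ylium triflate spanning the C7 oxygen and the C6 CH2O of the TBS-protected right bicycle (not isolated) | O1C[C@H]2[C@]3(C)CC[C@H](O[Si](C)(C)C(C)(C)C)C(C)(C)O[C@H]3CC[C@]2(C)[O+]=C1C.[O-]S(=O)(=O)C(F)(F)F | intermediate
4 | [(3S,5aS,6R,7S,9aS)-3-(tert-butyldimethylsilyloxy)-7-hydroxy-2,2,5a,7-tetramethyldecahydro-1-benzoxepin-6-yl]methyl acetate (not isolated; any tertiary acetate isomer converges on 5) | CC(=O)OC[C@H]1[C@]2(C)CC[C@H](O[Si](C)(C)C(C)(C)C)C(C)(C)O[C@H]2CC[C@]1(C)O | intermediate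
5 | (3S,5aS,6R,7S,9aS)-3-(tert-butyldimethylsilyloxy)-6-(hydroxymethyl)-2,2,5a,7-tetramethyldecahydro-1-benzoxepin-7-ol (trans-fused; 5a- and 7-CH3 axial, 7-OH and CH2OH equatorial) | OC[C@H]1[C@]2(C)CC[C@H](O[Si](C)(C)C(C)(C)C)C(C)(C)O[C@H]2CC[C@]1(C)O | intermediate
6 | (3S,5aS,6S,7S,9aS)-3-(tert-butyldimethylsilyloxy)-6-(iodomethyl)-2,2,5a,7-tetramethyldecahydro-1-benzoxepin-7-ol | IC[C@H]1[C@]2(C)CC[C@H](O[Si](C)(C)C(C)(C)C)C(C)(C)O[C@H]2CC[C@]1(C)O | intermediate
7 | geranyl bromide, (2E)-1-bromo-3,7-dimethylocta-2,6-diene | BrC/C=C(\C)CCC=C(C)C | starting material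
8 | N-methoxy-N-methylacetamide | CC(=O)N(C)OC | starting material
9 | lithium enolate of N-methoxy-N-methylacetamide (not isolated) | C=C(O[Li])N(C)OC | intermediate
10 | (4E)-N-methoxy-N,5,9-trimethyldeca-4,8-dienamide | CON(C)C(=O)CC/C=C(\C)CCC=C(C)C | intermediate
11 | (4S,5S,8S)-4,5:8,9-diepoxy-N-methoxy-N,5,9-trimethyldecanamide | CON(C)C(=O)CC[C@@H]1O[C@@]1(C)CC[C@@H]1OC1(C)C | intermediate
12 | (6S,7S,10S)-6,7:10,11-diepoxy-7,11-dimethyldodec-1-en-3-one | C=CC(=O)CC[C@@H]1O[C@@]1(C)CC[C@@H]1OC1(C)C | intermediate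
13 | lithium 7-alkoxide of the 6-(lithiomethyl) analogue of 6 (not isolated) | [Li]C[C@H]1[C@]2(C)CC[C@H](O[Si](C)(C)C(C)(C)C)C(C)(C)O[C@H]2CC[C@]1(C)O[Li] | intermediate
14 | organocopper(I) reagent from 13, TMEDA complex (not isolated) | [Cu]C[C@H]1[C@]2(C)CC[C@H](O[Si](C)(C)C(C)(C)C)C(C)(C)O[C@H]2CC[C@]1(C)O[Li] | intermediate
15 | (2Z,6S,7S,10S)-6,7:10,11-diepoxy-7,11-dimethyl-3-(trimethylsilyloxy)dodec-2-ene carrying at C1 the [(3S,5aS,6S,7S,9aS)-3-(tert-butyldimethylsilyloxy)-2,2,5a,7-tetramethyl-7-(trimethylsilyloxy)decahydro-1-benzoxepin-6-yl]methyl group | C[Si](C)(C)O/C(CC[C@@H]1O[C@@]1(C)CC[C@@H]1OC1(C)C)=C\CC[C@H]1[C@]2(C)CC[C@H](O[Si](C)(C)C(C)(C)C)C(C)(C)O[C@H]2CC[C@]1(C)O[Si](C)(C)C | intermediate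
16 | 1-[(3S,5aS,6S,9aS)-2,2,5a-trimethyl-7-oxo-3-(trimethylsilyloxy)decahydro-1-benzoxepin-6-yl]-2-[(3S,5aS,6S,7S,9aS)-3-(tert-butyldimethylsilyloxy)-2,2,5a,7-tetramethyl-7-(trimethylsilyloxy)decahydro-1-benzoxepin-6-yl]ethane (not isolated) | C[Si](C)(C)O[C@H]1CC[C@]2(C)[C@H](CCC(=O)[C@H]2CC[C@H]2[C@]3(C)CC[C@H](O[Si](C)(C)C(C)(C)C)C(C)(C)O[C@H]3CC[C@]2(C)O[Si](C)(C)C)OC1(C)C | intermediate
17 | 1-[(3S,5aS,6S,9aS)-3-hydroxy-2,2,5a-trimethyl-7-oxodecahydro-1-benzoxepin-6-yl]-2-[(3S,5aS,6S,7S,9aS)-3-(tert-butyldimethylsilyloxy)-7-hydroxy-2,2,5a,7-tetramethyldecahydro-1-benzoxepin-6-yl]ethane | O[C@H]1CC[C@]2(C)[C@H](CCC(=O)[C@H]2CC[C@H]2[C@]3(C)CC[C@H](O[Si](C)(C)C(C)(C)C)C(C)(C)O[C@H]3CC[C@]2(C)O)OC1(C)C | intermediate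
18 | 1-[(3S,5aS,6S,7R,9aS)-3,7-dihydroxy-2,2,5a,7-tetramethyldecahydro-1-benzoxepin-6-yl]-2-[(3S,5aS,6S,7S,9aS)-3-(tert-butyldimethylsilyloxy)-7-hydroxy-2,2,5a,7-tetramethyldecahydro-1-benzoxepin-6-yl]ethane | O[C@H]1CC[C@]2(C)[C@H](CC[C@@](C)(O)[C@H]2CC[C@H]2[C@]3(C)CC[C@H](O[Si](C)(C)C(C)(C)C)C(C)(C)O[C@H]3CC[C@]2(C)O)OC1(C)C | intermediate
19 | trilithium alkoxide of 18 (not isolated) | [Li]O[C@H]1CC[C@]2(C)[C@H](CC[C@@](C)(O[Li])[C@H]2CC[C@H]2[C@]3(C)CC[C@H](O[Si](C)(C)C(C)(C)C)C(C)(C)O[C@H]3CC[C@]2(C)O[Li])OC1(C)C | intermediate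
20 | 1-[(3S,5aS,6S,7R,9aS)-3,7-diacetoxy-2,2,5a,7-tetramethyldecahydro-1-benzoxepin-6-yl]-2-[(3S,5aS,6S,7S,9aS)-7-acetoxy-3-(tert-butyldimethylsilyloxy)-2,2,5a,7-tetramethyldecahydro-1-benzoxepin-6-yl]ethane | CC(=O)O[C@H]1CC[C@]2(C)[C@H](CC[C@@](C)(OC(C)=O)[C@H]2CC[C@H]2[C@]3(C)CC[C@H](O[Si](C)(C)C(C)(C)C)C(C)(C)O[C@H]3CC[C@]2(C)OC(C)=O)OC1(C)C | intermediate
21 | CNP0169816.1, 1-[(3S,5aS,6S,7R,9aS)-3,7-diacetoxy-2,2,5a,7-tetramethyldecahydro-1-benzoxepin-6-yl]-2-[(3S,5aS,6S,7S,9aS)-7-acetoxy-3-hydroxy-2,2,5a,7-tetramethyldecahydro-1-benzoxepin-6-yl]ethane | CC(=O)O[C@H]1CC[C@]2(C)[C@H](CC[C@@](C)(OC(C)=O)[C@H]2CC[C@H]2[C@]3(C)CC[C@H](O)C(C)(C)O[C@H]3CC[C@]2(C)OC(C)=O)OC1(C)C | target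

Total step count: 11
Longest linear sequence: 8 steps (steps 1–3 then 7–11, or steps 4–6 then 7–11)

Steps most likely to fail

Step 8. The silyl enol ether may be protodesilylated or alkylated on oxygen, or the silylated internal epoxide may be captured before the oxepane oxonium has formed, so that the epoxonium ion collapses by hydride shift or elimination instead of closing the cyclohexanone. The fallback changes the terminating nucleophile to a more acid-stable and weaker π-donor, which also keeps oxepane formation ahead of C–C bond formation. It sets out from 15: MeLi and then PhNTf2 convert the enol silane into the (Z)-enol triflate F1; Kumada-type coupling with Me3SiCH2MgCl under Pd(PPh3)4 gives the trisubstituted allylsilane F2; the same TMSOTf/DTBMP cascade closes oxepane and cyclohexane with transfer of silicon to give the 7-methylene bicycle F3; ozonolysis (O3, then Me2S) comes back to the route at 16, which is methanolysed to 17 as before.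

Step 2. The acetate-deactivated 2,3-alkene may fail to intercept the epoxonium ion, or the tertiary cation may lose a proton faster than it is captured by the acetate carbonyl, giving alkene mixtures. The fallback uses carbon termination by a β-keto ester and installs the carbinol afterwards. It sets out from 11: the lithium enolate of methyl acetate acylates the Weinreb amide to give methyl (6S,7S,10S)-6,7:10,11-diepoxy-7,11-dimethyl-3-oxododecanoate F4; TBSOTf/DTBMP cyclises it through its enol to the bicyclic β-keto ester F5; Wittig methylenation gives the 7-methylene ester F6; m-CPBA epoxidises the exocyclic alkene from the equatorial face, away from the axial C5a methyl, to give the spiro-epoxide F7; LiAlH4 opens the epoxide at CH2 and reduces the ester, coming back to the route at 5.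

Step 7. Generation of the functionalised organocopper may be incomplete, halide and silyl chloride may open the epoxides, and the labile enol silane may hydrolyse on isolation. The fallback replaces the stoichiometric organometallic by a nickel-catalysed reductive conjugate addition. It sets out from 6 and 12: NiCl2(dme)/terpyridine, Mn and Et3SiCl give the triethylsilyl enol ether F8 directly (either enol geometry converges, because C6 is equilibrated later); F8 is cyclised under the conditions of step 8 and comes back to the route at 17.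

Further compounds
F1 | step 8 | (Z)-enol triflate corresponding to 15 (OTf in place of the enol OSiMe3) | FC(F)(F)S(=O)(=O)O/C(CC[C@@H]1O[C@@]1(C)CC[C@@H]1OC1(C)C)=C\CC[C@H]1[C@]2(C)CC[C@H](O[Si](C)(C)C(C)(C)C)C(C)(C)O[C@H]2CC[C@]1(C)O[Si](C)(C)C
F2 | step 8 | (Z)-allylsilane corresponding to 15 (CH2SiMe3 in place of the enol OSiMe3) | C[Si](C)(C)C/C(CC[C@@H]1O[C@@]1(C)CC[C@@H]1OC1(C)C)=C\CC[C@H]1[C@]2(C)CC[C@H](O[Si](C)(C)C(C)(C)C)C(C)(C)O[C@H]2CC[C@]1(C)O[Si](C)(C)C
F3 | step 8 | 7-methylene analogue of 16 (exocyclic C=CH2 in place of the left C7 ketone) | C[Si](C)(C)O[C@H]1CC[C@]2(C)[C@H](CCC(=C)[C@H]2CC[C@H]2[C@]3(C)CC[C@H](O[Si](C)(C)C(C)(C)C)C(C)(C)O[C@H]3CC[C@]2(C)O[Si](C)(C)C)OC1(C)C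
F4 | step 2 | methyl (6S,7S,10S)-6,7:10,11-diepoxy-7,11-dimethyl-3-oxododecanoate | COC(=O)CC(=O)CC[C@@H]1O[C@@]1(C)CC[C@@H]1OC1(C)C
F5 | step 2 | methyl (3S,5aS,6S,9aS)-3-(tert-butyldimethylsilyloxy)-2,2,5a-trimethyl-7-oxodecahydro-1-benzoxepine-6-carboxylate (trans-fused, ester equatorial) | COC(=O)[C@H]1[C@]2(C)CC[C@H](O[Si](C)(C)C(C)(C)C)C(C)(C)O[C@H]2CCC1=O
F6 | step 2 | 7-methylene analogue of F5 (trans-fused, ester equatorial) | COC(=O)[C@H]1[C@]2(C)CC[C@H](O[Si](C)(C)C(C)(C)C)C(C)(C)O[C@H]2CCC1=C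
F7 | step 2 | spiro-epoxide of F6 with the epoxide oxygen equatorial and the CH2 axial at C7 | COC(=O)[C@H]1[C@]2(C)CC[C@H](O[Si](C)(C)C(C)(C)C)C(C)(C)O[C@H]2CC[C@@]13CO3
F8 | step 7 | triethylsilyl enol ether analogue of 15 with the right C7 hydroxyl free (Z isomer drawn) | CC[Si](CC)(CC)O/C(CC[C@@H]1O[C@@]1(C)CC[C@@H]1OC1(C)C)=C\CC[C@H]1[C@]2(C)CC[C@H](O[Si](C)(C)C(C)(C)C)C(C)(C)O[C@H]2CC[C@]1(C)O
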